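After 12.0 h the west flask still holds 11.4% of its left-handed substrate and 91.0% of its right-handed substrate, and I reckon with these fractions left, not with the product made. I assume that both mirror images meet the same partner and the same catalyst, so that the logarithms of their fractions left keep one ratio however those two run down. Pooled over the west readings at 6.00 h and 12.0 h, that ratio reads 23.9, and I carry it as the selectivity factor.

in all of them: left-handed substrate 0.020 M; right-handed substrate 0.020 M; free catalyst 0.1 mol%

| charge | partner | protic impurity | remark | time |
|---|---|---|---|---|
| west | 1.2 equiv | 2 mM | run made earlier |  |
| south | 2.9 equiv | 2 mM | run made earlier |  |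
| south-west | 7.2 equiv | 2 mM | run made earlier |  |
| blue | 1.50 equiv | 2.00 mM |  | 12 h |
| grey | 6.00 equiv | 2.00 mM |  | 4.0 h |

- west (time / h: left-handed product / %, right-handed product / %): 1.00: 21.8, 1.4; 2.00: 30.4, 1.5; 3.00: 35.2, 1.9; 6.00: 41.0, 3.3; 12.0: 44.3, 4.5
- south (time / h: left-handed product / %, right-handed product / %): 1.00: 38.9, 2.5; 2.00: 46.1, 5.5; 3.00: 49.1, 6.5; 6.00: 49.6, 10.9; 12.0: 50.0, 16.9
- south-west (time / h: left-handed product / %, right-handed product / %): 2.50: 49.9, 15.6; 5.00: 50.2, 24.5; 8.00: 49.9, 30.9; 10.0: 50.2, 35.1; 12.0: 50.2, 36.9

(scatter of a reading: 0.3 percentage points)

- free catalyst is single-handed; left-handed substrate and right-handed substrate are mirror images of each other, charged as a racemate, each of them at the stated concentration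
- the earlier runs were read with a standard deviation of 0.3 percentage points
- an excess is the difference of the two amounts in percent of their sum
- an excess is below zero if the other one leads

- the flask that ends with the higher excess of left-handed product over right-handed product, or "neither" when 2 percentage points or less lies between them (blue / grey / neither)
- excess of left-handed product over right-handed product at the end, blue
- excess of left-handed product over right-handed product at the end, grey

West and blue look nearly the same, 1.2 equiv of partner against 1.50 equiv, with the same 2.00 mM of protic impurity, which I take to use up partner. West slows late, gaining 3.3 percentage points of left-handed product between 6.00 h and 12.0 h, while blue has the wider margin, so I expect it to run further along the same curve. I judge its 12 h to be worth 2.00 h to 3.00 h of the south flask, and the left-handed substrate south has left at those times, put through the selectivity factor, gives an excess from 80.2% down to 72.8%.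

Grey resembles south-west, whose left-handed product already reads 49.9% at 2.50 h, so grey's excess hangs on the right-handed substrate. With partner in large excess I treat the fall of that substrate as roughly pseudo-first-order, and south-west's logarithm at 5.00 h, scaled by equivalents and time, gives my estimate for grey of 63.8% of it left, an excess of 46.9%, lower than my range for blue.

The forecast names blue, with 75% for blue and 49% for grey, on the ground: “Excess partner erodes selectivity, so blue ends higher.” Its blue lies inside my range, and its grey stands a little above mine.

The flasks give blue as the higher, at 76.8% for blue and 46.2% for grey.

    partner + free catalyst + left-handed substrate → free catalyst + left-handed product (k = 27000 L² mol⁻² min⁻¹)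
    free catalyst → spent catalyst (k = 8.50 × 10⁻⁴ min⁻¹)
    partner + free catalyst + right-handed substrate → free catalyst + right-handed product (k = 1100 L² mol⁻² min⁻¹)
    partner + protic impurity → quenched reagent (k = 0.180 L mol⁻¹ min⁻¹)

Grey run with blue's equivalents of partner reaches 83.9%, so the difference in equivalents may be called the main reason for the gap, while grey given blue's time reads 20.5%, so the difference in time is a part of it, working the other way. In blue 3.6% of the left-handed substrate remains at the end, and the selectivity factor turns that into 87.0% of the right-handed substrate, against 87% found. In the neighbour, like blue but with 0.17 mol% of free catalyst, 0.97% of the left-handed substrate turns into 82.4% of the right-handed substrate against 83% found, and its excess ends at 70.4%.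

(Readings and results were generated by integration with constants of no real substance, noise included.)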